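Litres per mole were the unit in which I weighed the next charge: the south-west flask, with 0.120 M of free catalyst, and what that catalyst would buy by 17 min.

| flask | starting material | partner | free catalyst | time |
|---|---|---|---|---|
| south | 1.00 M | 1.20 M | 0.0500 M |  |
| north-east | 0.400 M | 0.600 M | 0.0500 M |  |
| north-west | 1.50 M | 1.20 M | 0.0500 M |  |
| south-east | 1.00 M | 1.20 M | 0.0750 M |  |
| south-west | 1.00 M | 1.20 M | 0.120 M | 17 min |

- south run (time / min: [starting material] / M): 1.3: 0.785; 3.9: 0.538; 7.5: 0.396; 12: 0.313; 17: 0.248
- north-east run (time / min: [starting material] / M): 1.3: 0.365; 3.9: 0.282; 7.5: 0.219; 12: 0.172; 17: 0.151
- north-west run (time / min: [starting material] / M): 1.3: 1.154; 3.9: 0.787; 7.5: 0.570; 12: 0.478; 17: 0.371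
- south-east run (time / min: [starting material] / M): 1.3: 0.708; 3.9: 0.485; 7.5: 0.340; 12: 0.262; 17: 0.224

(each reading ± 0.01 M)

* the exponent of [partner] in the starting rate at the charge of the south run (at the point where two percent of the starting material have become product)
* the exponent of [free catalyst] in the starting rate at the charge of the south run (at the point where two percent of the starting material have become product)
* starting material in the south-west run at 17 min, as a share of the starting material charged

- Overall: starting material + partner -> product, with free catalyst as catalyst.
- Constant volume, constant temperature.
- "The second partner" is partner.
- An order is taken over about fifteen percent of the charge, up and down.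

**Starting orders.** I replaced each early curve by its mean: the loss of starting material up to a reading, set against the means of c(starting material) and c(partner) over that span, assuming first order in starting material as the overall equation has it. To 1.3 min the south-east run lost 1.36 times what the south run lost, on 1.50 times the free catalyst; with the means divided out, that reads as a free-catalyst order of 0.952. The south and north-east runs share their free catalyst, and to 3.9 min, where the north-east loss is 0.118 M against a scatter of 0.01 M, they read as a partner order of 0.947. I committed to first order in both.

**Exposure clock.** With that law, and counting each starting material lost as one partner lost, I took the logarithm of c(partner)/c(starting material), subtracted its value at the charge, and divided by the charge of partner less that of starting material, the limiting reagent of the south run. At 17 min the south run gave 2.05 L mol⁻¹: the catalyst exposure, the time integral of rate constant times c(free catalyst). Its mean per minute over the 17 min was 0.702 of the mean to 3.9 min, so I used the figure at 17 min and no other time. Carried to the north-east run, with the same free catalyst but another charge, it gave 0.159 M at 17 min, against a reading of 0.151 M.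

**The decision.** The south-east run reached 2.28 L mol⁻¹, 1.11 times the south value, less than its catalyst ratio; the scatter of one reading moves this by 0.105 L mol⁻¹. Assuming equal steps of exposure per factor of catalyst, I reckoned 2.55 L mol⁻¹ for the south-west run, hence 20.0% of its starting material left, a gain of 2.4 percentage points on the south-east run. I kept the charge as a test of this rule, not as a route to conversion.

**Forecast and flask.** The forecast, made from the same runs, gave a partner order of 0.5, below my figure, a catalyst order of 0.9 and 17% left, below my share, and it pointed to “catalyst loss, roughly second order in catalyst”. The flask gave 1.0, 1.0 and 19.4%.

    free catalyst + starting material + partner → product + free catalyst (2.280 L² mol⁻² min⁻¹)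
    2 starting material → homo dimer (0.03282 L mol⁻¹ min⁻¹)
    free catalyst + product → spent catalyst + product (0.3492 L mol⁻¹ min⁻¹)

**Lost catalyst.** The 19.4% of the south-west run corresponds to an exposure of 2.63 L mol⁻¹, which is 1.28 times that of the south run on 2.40 times its free catalyst. Starting material stays that high in the south-west run because product turns free catalyst into spent catalyst. With that step taken away, the south-west run holds 5.86% of its starting material at 17 min, against 19.4%.

(The data stem from a simulated flask for an exercise; scatter was added.)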